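The target is epigallocatechin-(4β→8)-catechin. Everything rests on opening the lower pyran ring (ring F) at O1–C2. This leads back to a 2'-hydroxychalcone whose phloroglucinol ring (ring D) already carries upper C4. The feature used is that the oxygen on lower C8a sits between C8, the carbon bonded to upper C4, and the acyl-bearing C4a. With the other two ring D oxygens benzylated, only this oxygen can add to the enone. One catalytic asymmetric oxa-Michael addition therefore closes ring F, fixes the 4→8 connectivity and sets lower C2. The precursor is a perbenzylated, C8-brominated epigallocatechin bonded through C4β to that chalcone.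

Key step: step 8

**Notation.** Upper unit: rings A (benzo), B (pendant aryl) and C (pyran). Lower unit: rings D, E and F in the same sense. Atom numbers are flavan numbers. U stands for the 8-bromo-3,5,7,3',4',5'-hexa-O-benzyl-epigallocatechin-4β-yl residue. It keeps the 2R,3R centres of epigallocatechin, and its C4 bond is trans to the 3-benzyloxy group.

**Design points**
- **Hydroxyl defined early.** A phloroacetophenone with a C3 substituent has two carbonyl-chelated hydroxyls, and a late dibenzylation would have to tell them apart. The acetophenone therefore enters the coupling already as its 4,6-dibenzyl ether, so the ring-closing hydroxyl is fixed before the C–C bond is made.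
- **Bromine cap.** The acetophenone is a weak nucleophile, so a bromine on upper C8 blocks self-condensation of the electrophile. It is a spectator that leaves in the final hydrogenolysis.
- **Epimers, not enantiomers.** The upper unit is enantiopure, so loss of configuration at lower C2 is epimerisation. The two flavanones are separable diastereomers.
- **No metal enolate.** A flavanone metal enolate expels the C8a phenoxide, so the C3 oxygen is introduced through a neutral silyl enol ether.
- **Descriptors.** 2S in the flavanone and 2R in the catechin unit describe the same spatial arrangement. The descriptor changes only when C3 gains an oxygen.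

**Assumption:** which of the two pseudo-enantiomeric cinchona thioureas sends the oxygen to the Si face of this chalcone cannot be fixed on paper, because the chiral upper unit adds its own bias. The catalyst that leads to the drawn configuration is meant, and the first run shows which it is.

## Route

Step 1
Reactants: 1 (−)-epigallocatechin
Product: 2 5,7,3',4',5'-penta-O-benzyl-(−)-epigallocatechin (2R,3R; 3-OH free)
Conditions: BnBr (5.5 equiv), K2CO3 (6 equiv), DMF, argon, 0 °C → rt
Reagents that add atoms: benzyl bromide BrCc1ccccc1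
Why: Williamson ether synthesis: carbonate deprotonates only the five phenols and not the C3 alcohol, and the mild base, low temperature and exclusion of air keep the 2,3-cis flavan from epimerising at C2, so both stereocentres of 1 are carried through.

Step 2
Reactants: 2 5,7,3',4',5'-penta-O-benzyl-(−)-epigallocatechin
Product: 3 3,5,7,3',4',5'-hexa-O-benzyl-(−)-epigallocatechin (2R,3R)
Conditions: NaH (1.5 equiv), BnBr (1.5 equiv), Bu4NI (cat.), DMF, 0 °C → rt
Reagents that add atoms: benzyl bromide BrCc1ccccc1
Why: Williamson ether synthesis on the remaining secondary alkoxide; with every phenol capped the pyran ring cannot open under NaH, so C2 and C3 stay as they are, and the later cyclisation substrate will hold only one acidic proton.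

Step 3
Reactants: 3 3,5,7,3',4',5'-hexa-O-benzyl-(−)-epigallocatechin
Product: 4 8-bromo-3,5,7,3',4',5'-hexa-O-benzyl-(−)-epigallocatechin
Conditions: NBS (1.0 equiv), CH2Cl2, dark, −78 → 0 °C
Reagents that add atoms: N-bromosuccinimide O=C1CCC(=O)N1Br
Why: Electrophilic aromatic bromination: in 5,7-dibenzyloxyflavans C8 (next to O1) is more reactive and less crowded than C6 (between two benzyloxy groups), and the halogen caps the position through which a C4 cation would otherwise attack a second molecule in step 6.

Step 4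
Reactants: 4 8-bromo-3,5,7,3',4',5'-hexa-O-benzyl-(−)-epigallocatechin
Product: 5 8-bromo-4β-(2-ethoxyethoxy)-3,5,7,3',4',5'-hexa-O-benzyl-epigallocatechin (2,3-cis; 3,4-trans)
Conditions: DDQ (1.5 equiv), 2-ethoxyethanol (5 equiv), CH2Cl2, rt
Reagents that add atoms: 2-ethoxyethanol CCOCCO
Why: DDQ benzylic oxidation: hydride abstraction from C4 gives a cation stabilised by ring A, which the alcohol traps on the β face, anti to the 3-benzyloxy and 2-aryl groups, giving the usual acetal-like C4 leaving group of flavan-3-ol coupling chemistry.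

Step 5
Reactants: 6 2,4,6-trihydroxyacetophenone
Product: 7 4,6-bis(benzyloxy)-2-hydroxyacetophenone
Conditions: BnBr (2.1 equiv), K2CO3 (2.5 equiv), acetone, reflux
Reagents that add atoms: benzyl bromide BrCc1ccccc1
Why: Partial Williamson ether synthesis: the para hydroxyl and one of the two equivalent ortho hydroxyls are alkylated, after which the last one is held in a hydrogen bond to the carbonyl and resists, so the symmetric triol can give only this dibenzyl ether.

Step 6
Reactants: 5 8-bromo-4β-(2-ethoxyethoxy)-hexa-O-benzyl-epigallocatechin; 7 4,6-bis(benzyloxy)-2-hydroxyacetophenone (3 equiv, excess recovered)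
Product: 8 1-[4,6-bis(benzyloxy)-2-hydroxy-3-U-phenyl]ethanone
Conditions: Me3SiOTf (0.2 equiv), 4 Å MS, CH2Cl2, −78 → −20 °C; Et3N quench
Reagents that add atoms: none
Why: Friedel–Crafts alkylation by a flavan-4-yl cation, the bond-forming reaction of procyanidin synthesis: ionisation of the C4 ether is reversible whereas C–C bond formation is not, the bromine cap and the excess of 7 suppress self-condensation, C3 of 7 (flanked by OH and OBn, the carbon at which this acetophenone is also C-glycosylated) reacts rather than C5 (between two OBn groups), and approach anti to the 3-benzyloxy group sets upper C4 as 4β (3,4-trans).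

Step 7
Reactants: 8 1-[4,6-bis(benzyloxy)-2-hydroxy-3-U-phenyl]ethanone; 9 3,4-bis(benzyloxy)benzaldehyde (1.5 equiv)
Product: 10 (E)-1-[4,6-bis(benzyloxy)-2-hydroxy-3-U-phenyl]-3-[3,4-bis(benzyloxy)phenyl]prop-2-en-1-one (the 2'-hydroxychalcone)
Conditions: KOH (50% aq, excess), EtOH/THF, rt; cold aq citric acid to pH 5
Reagents that add atoms: none
Why: Claisen–Schmidt condensation: the methyl ketone enolate adds to the non-enolisable aldehyde and E1cB loss of water gives the conjugated E-enone, which in strong base rests as the open phenoxide and is released as the chalcone by cold, mild acidification.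

Step 8
Reactants: 10 the 2'-hydroxychalcone
Product: 11 (2S)-5,7,3',4'-tetrakis(benzyloxy)-8-U-flavanone
Conditions: N-[3,5-bis(trifluoromethyl)phenyl]thiourea of 9-amino-9-deoxy-epi-quinidine or -epi-quinine (20 mol %, the one pseudo-enantiomer that gives the (2S)-flavanone), toluene, 4 Å MS, dark, 0 °C → rt; stopped before equilibrium, filtered through silica
Reagents that add atoms: none
Why: The quinuclidine nitrogen takes the only acidic proton of 10 (the hydroxyl on the carbon that becomes lower C8a) while the thiourea N–H pair binds the enone carbonyl, the phenoxide oxygen adds to Cβ, and the enol formed is protonated at C3 by the ammonium ion. This is the organocatalytic asymmetric intramolecular oxa-Michael cyclisation of 2'-hydroxychalcones to flavanones, the laboratory counterpart of chalcone isomerase. Ring F closes in the 6-endo-trig mode with formation of lower O1–C2. Lower C2 is set by the catalyst, which must expose the Si face of Cβ to give 2S; the enantiopure unit U turns the two outcomes into diastereomers, so it adds a matched or mismatched bias and allows a minor epimer to be removed by chromatography. The 4→8 regiochemistry needs no control in this step because the 4'- and 6'-oxygens are benzylated, and the 6'-benzyloxy group twists the aroyl group out of plane, which weakens the chelate and favours the closed form. Since the addition is reversible, the run is kept cold, the basic catalyst is stripped off at once, recovered 10 is recycled and 11 goes straight into step 9.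

Step 9
Reactants: 11 (2S)-5,7,3',4'-tetrakis(benzyloxy)-8-U-flavanone
Product: 14 (2R,3R)-5,7,3',4'-tetrakis(benzyloxy)-3-hydroxy-8-U-flavanone (2,3-trans dihydroflavonol), via trimethylsilyl enol ether 12 (not isolated), via silyloxy epoxide 13 (not isolated)
Conditions: Et3N (3 equiv) then Me3SiOTf (2 equiv), CH2Cl2, −78 → 0 °C, cold aq NaHCO3 wash; crude, dimethyldioxirane (1.2 equiv, acetone), CH2Cl2, −40 → 0 °C; aq citric acid, THF, 0 °C
Reagents that add atoms: dimethyldioxirane CC1(C)OO1; trimethylsilyl triflate C[Si](C)(C)OS(=O)(=O)C(F)(F)F (its silyl group stays only in 12 and 13)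
Why: Rubottom oxidation: soft enolisation with silyl triflate and amine gives the neutral enol ether without a free enolate that could expel the C8a phenoxide and scramble C2, the dioxirane then epoxidises C3=C4 on the face away from the C2 aryl group, and hydrolysis gives the 2,3-trans ketol (3R), which is also the more stable diequatorial isomer.

Step 10
Reactants: 14 (2R,3R)-dihydroflavonol
Product: 15 (2R,3S,4R)-5,7,3',4'-tetrakis(benzyloxy)-8-U-flavan-3,4-diol (2,3-trans; 3,4-trans expected)
Conditions: NaBH4 (2 equiv), THF/EtOH, 0 °C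
Reagents that add atoms: none
Why: Borohydride 1,2-reduction of the aryl ketone, expected to give the 3,4-trans diol as with other 2,3-trans dihydroflavonols; it ends the retro-Michael lability of C2, and the new C4 centre is erased in step 11, so its configuration is of no consequence.

Step 11
Reactants: 15 (2R,3S,4R)-flavan-3,4-diol
Product: 16 8-bromo-3,5,7,3',4',5'-hexa-O-benzyl-epigallocatechin-(4β→8)-5,7,3',4'-tetra-O-benzyl-(+)-catechin (lower unit 2R,3S; lower 3-OH free)
Conditions: Et3SiH (10 equiv), CF3CO2H (3 equiv), CH2Cl2 (dilute), −40 → −20 °C; aq NaHCO3 quench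
Reagents that add atoms: none
Why: Ionic hydrogenation: the C4 hydroxyl ionises easily because the cation is stabilised by the 5- and 7-benzyloxy groups and O1, the excess silane traps it faster than any arene can at high dilution, the non-benzylic C3 hydroxyl cannot ionise, and the short cold exposure to dilute acid spares the C4–C8 bond.

Step 12
Reactants: 16 the bromo deca-O-benzyl dimer
Product: 17 epigallocatechin-(4β→8)-catechin, upper unit 2R,3R,4R and lower unit 2R,3S (target)
Conditions: H2 (1 atm), Pd(OH)2/C, Et3N (1.2 equiv), THF/MeOH/H2O, rt; filtration under argon, Sephadex LH-20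
Reagents that add atoms: none
Why: Catalytic hydrogenolysis of the ten benzyl ethers with concurrent hydrodebromination of C8; the amine takes up the HBr so that the acid-labile interflavan bond survives, and no stereocentre is touched under these neutral, mild conditions.

## Compound list

1 | (−)-epigallocatechin | Oc1cc(O)c2c(c1)O[C@H](c1cc(O)c(O)c(O)c1)[C@H](O)C2 | starting material
2 | 5,7,3',4',5'-penta-O-benzyl-(−)-epigallocatechin | c9ccccc9COc1cc(OCc9ccccc9)c2c(c1)O[C@H](c1cc(OCc9ccccc9)c(OCc9ccccc9)c(OCc9ccccc9)c1)[C@H](O)C2 | intermediate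
3 | 3,5,7,3',4',5'-hexa-O-benzyl-(−)-epigallocatechin | c9ccccc9COc1cc(OCc9ccccc9)c2c(c1)O[C@H](c1cc(OCc9ccccc9)c(OCc9ccccc9)c(OCc9ccccc9)c1)[C@H](OCc9ccccc9)C2 | intermediate
4 | 8-bromo-hexa-O-benzyl-(−)-epigallocatechin | c9ccccc9COc1cc(OCc9ccccc9)c2c(c1Br)O[C@H](c1cc(OCc9ccccc9)c(OCc9ccccc9)c(OCc9ccccc9)c1)[C@H](OCc9ccccc9)C2 | intermediate
5 | 8-bromo-4β-(2-ethoxyethoxy)-hexa-O-benzyl-epigallocatechin | c9ccccc9COc1cc(OCc9ccccc9)c2c(c1Br)O[C@H](c1cc(OCc9ccccc9)c(OCc9ccccc9)c(OCc9ccccc9)c1)[C@H](OCc9ccccc9)[C@H]2OCCOCC | intermediate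
6 | 2,4,6-trihydroxyacetophenone | CC(=O)c1c(O)cc(O)cc1O | starting material
7 | 4,6-bis(benzyloxy)-2-hydroxyacetophenone | CC(=O)c1c(O)cc(OCc9ccccc9)cc1OCc9ccccc9 | intermediate
8 | 1-[4,6-bis(benzyloxy)-2-hydroxy-3-U-phenyl]ethanone | c9ccccc9COc1cc(OCc9ccccc9)c2c(c1Br)O[C@H](c1cc(OCc9ccccc9)c(OCc9ccccc9)c(OCc9ccccc9)c1)[C@H](OCc9ccccc9)[C@H]2c1c(OCc9ccccc9)cc(OCc9ccccc9)c(C(C)=O)c1O | intermediate
9 | 3,4-bis(benzyloxy)benzaldehyde | O=Cc1ccc(OCc9ccccc9)c(OCc9ccccc9)c1 | starting material
10 | (E)-2'-hydroxychalcone bonded at C3' to U (key-step precursor) | c9ccccc9COc1cc(OCc9ccccc9)c2c(c1Br)O[C@H](c1cc(OCc9ccccc9)c(OCc9ccccc9)c(OCc9ccccc9)c1)[C@H](OCc9ccccc9)[C@H]2c1c(OCc9ccccc9)cc(OCc9ccccc9)c(C(=O)/C=C/c3ccc(OCc9ccccc9)c(OCc9ccccc9)c3)c1O | intermediate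
11 | (2S)-5,7,3',4'-tetrakis(benzyloxy)-8-U-flavanone (key-step product) | c9ccccc9COc1cc(OCc9ccccc9)c2c(c1Br)O[C@H](c1cc(OCc9ccccc9)c(OCc9ccccc9)c(OCc9ccccc9)c1)[C@H](OCc9ccccc9)[C@H]2c1c(OCc9ccccc9)cc(OCc9ccccc9)c2c1O[C@H](c1ccc(OCc9ccccc9)c(OCc9ccccc9)c1)CC2=O | intermediate
12 | (2S)-4-trimethylsilyloxy-flav-3-ene (silyl enol ether of 11) | c9ccccc9COc1cc(OCc9ccccc9)c2c(c1Br)O[C@H](c1cc(OCc9ccccc9)c(OCc9ccccc9)c(OCc9ccccc9)c1)[C@H](OCc9ccccc9)[C@H]2c1c(OCc9ccccc9)cc(OCc9ccccc9)c2c1O[C@H](c1ccc(OCc9ccccc9)c(OCc9ccccc9)c1)C=C2O[Si](C)(C)C | intermediate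
13 | 3,4-epoxy-4-trimethylsilyloxyflavan, epoxide oxygen on the face opposite the C2 aryl group | c9ccccc9COc1cc(OCc9ccccc9)c2c(c1Br)O[C@H](c1cc(OCc9ccccc9)c(OCc9ccccc9)c(OCc9ccccc9)c1)[C@H](OCc9ccccc9)[C@H]2c1c(OCc9ccccc9)cc(OCc9ccccc9)c2c1O[C@H](c1ccc(OCc9ccccc9)c(OCc9ccccc9)c1)[C@H]3O[C@@]23O[Si](C)(C)C | intermediate
14 | (2R,3R)-5,7,3',4'-tetrakis(benzyloxy)-3-hydroxy-8-U-flavanone | c9ccccc9COc1cc(OCc9ccccc9)c2c(c1Br)O[C@H](c1cc(OCc9ccccc9)c(OCc9ccccc9)c(OCc9ccccc9)c1)[C@H](OCc9ccccc9)[C@H]2c1c(OCc9ccccc9)cc(OCc9ccccc9)c2c1O[C@H](c1ccc(OCc9ccccc9)c(OCc9ccccc9)c1)[C@@H](O)C2=O | intermediate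
15 | (2R,3S,4R)-5,7,3',4'-tetrakis(benzyloxy)-8-U-flavan-3,4-diol | c9ccccc9COc1cc(OCc9ccccc9)c2c(c1Br)O[C@H](c1cc(OCc9ccccc9)c(OCc9ccccc9)c(OCc9ccccc9)c1)[C@H](OCc9ccccc9)[C@H]2c1c(OCc9ccccc9)cc(OCc9ccccc9)c2c1O[C@H](c1ccc(OCc9ccccc9)c(OCc9ccccc9)c1)[C@@H](O)[C@@H]2O | intermediate
16 | 8-bromo-hexa-O-benzyl-epigallocatechin-(4β→8)-5,7,3',4'-tetra-O-benzyl-(+)-catechin | c9ccccc9COc1cc(OCc9ccccc9)c2c(c1Br)O[C@H](c1cc(OCc9ccccc9)c(OCc9ccccc9)c(OCc9ccccc9)c1)[C@H](OCc9ccccc9)[C@H]2c1c(OCc9ccccc9)cc(OCc9ccccc9)c2c1O[C@H](c1ccc(OCc9ccccc9)c(OCc9ccccc9)c1)[C@@H](O)C2 | intermediate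
17 | epigallocatechin-(4β→8)-catechin | Oc1cc(O)c2c(c1)O[C@H](c1cc(O)c(O)c(O)c1)[C@H](O)[C@H]2c1c(O)cc(O)c2c1O[C@H](c1ccc(O)c(O)c1)[C@@H](O)C2 | target

Total step count: 12. Longest linear sequence: 11 (steps 1–4 and 6–12, from 1 to 17).

## Steps most likely to fail

**1. Step 8.**
- What may go wrong: the chelated, crowded phenol and the electron-rich enone may add slowly. Facial selectivity may be poor if catalyst and upper unit are mismatched. Retro-addition may erode the kinetic preference.
- Fallback: give up catalyst control and use the resident stereocentres for separation. Setting out from 10, an achiral thermodynamic oxa-Michael cyclisation (NaOAc, EtOH/THF, reflux) forms 11 together with its lower C2 epimer, the (2R)-flavanone F1. The two are diastereomers and are parted by chromatography. F1 and recovered 10 are returned to the same equilibration, and the route is rejoined at 11.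

**2. Step 6.**
- What may go wrong: the acetophenone may capture the cation too slowly. The cation may then be lost through attack on C6 of a second molecule or through elimination, or substitution may stray to C5 of the nucleophile.
- Fallback: arylate first and differentiate the hydroxyls afterwards. Setting out from 5 and 6, the unprotected triol is more nucleophilic and its two free ring carbons are equivalent. It is alkylated with Sc(OTf)3 (10 mol %) in THF/CH2Cl2 to give the C-arylated trihydroxyacetophenone F2. Dibenzylation (BnBr 2.1 equiv, K2CO3, DMF, rt) should then spare the hydroxyl wedged between the acetyl group and U, and the route is rejoined at 8.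

**3. Step 9.**
- What may go wrong: silylation of the peri-hindered ketone may be incomplete. Ring F may open, with epimerisation at C2, during enol ether formation. The benzyloxyarenes may be over-oxidised.
- Fallback: remove the carbonyl first and bring in the C3 oxygen by hydroboration.
  - Setting out from 11, NaBH4 (THF/EtOH, 0 °C) gives the 2,4-cis-flavan-4-ol F3.
  - Pyridinium tosylate (cat., toluene, 4 Å MS, 40 °C, dark) dehydrates it to the (2S)-flav-3-ene F4.
  - Hydroboration–oxidation (BH3·THF, 0 °C, then NaBO3·4H2O) places boron on C3, away from the aryl-stabilised C4 and anti to the C2 aryl group. This gives the 2,3-trans alcohol directly.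
  - The route is rejoined at 16, bypassing 14 and 15.

## Further compounds

F1 | step 8 | (2R)-5,7,3',4'-tetrakis(benzyloxy)-8-U-flavanone (lower C2 epimer of 11) | c9ccccc9COc1cc(OCc9ccccc9)c2c(c1Br)O[C@H](c1cc(OCc9ccccc9)c(OCc9ccccc9)c(OCc9ccccc9)c1)[C@H](OCc9ccccc9)[C@H]2c1c(OCc9ccccc9)cc(OCc9ccccc9)c2c1O[C@@H](c1ccc(OCc9ccccc9)c(OCc9ccccc9)c1)CC2=O
F2 | step 6 | 1-[2,4,6-trihydroxy-3-U-phenyl]ethanone | c9ccccc9COc1cc(OCc9ccccc9)c2c(c1Br)O[C@H](c1cc(OCc9ccccc9)c(OCc9ccccc9)c(OCc9ccccc9)c1)[C@H](OCc9ccccc9)[C@H]2c1c(O)cc(O)c(C(C)=O)c1O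
F3 | step 9 | (2S,4S)-5,7,3',4'-tetrakis(benzyloxy)-8-U-flavan-4-ol (2,4-cis) | c9ccccc9COc1cc(OCc9ccccc9)c2c(c1Br)O[C@H](c1cc(OCc9ccccc9)c(OCc9ccccc9)c(OCc9ccccc9)c1)[C@H](OCc9ccccc9)[C@H]2c1c(OCc9ccccc9)cc(OCc9ccccc9)c2c1O[C@H](c1ccc(OCc9ccccc9)c(OCc9ccccc9)c1)C[C@@H]2O
F4 | step 9 | (2S)-5,7,3',4'-tetrakis(benzyloxy)-8-U-flav-3-ene | c9ccccc9COc1cc(OCc9ccccc9)c2c(c1Br)O[C@H](c1cc(OCc9ccccc9)c(OCc9ccccc9)c(OCc9ccccc9)c1)[C@H](OCc9ccccc9)[C@H]2c1c(OCc9ccccc9)cc(OCc9ccccc9)c2c1O[C@H](c1ccc(OCc9ccccc9)c(OCc9ccccc9)c1)C=C2
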